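**Plan**

- Retrosynthesis: the five O-benzyl groups are removed last. Ring C of the flavanone is then cut at C2–C3 and O1–C8a together, giving 4-(benzyloxy)benzaldehyde and a 2-fluoroaryl methyl ketone (used as its silyl enol ether). Behind that come the acetyl–aryl bond (Stille), the flavone ring (chalcone, then O–C closure), the diaryl ether C–O bond (SNAr on 4-fluorobenzaldehyde) and the two C–OBn bonds of the ring A unit.
- Enabling feature: in the flavanone the C4 carbonyl sits ortho to C8a of ring A. An acetyl group on a ring A whose C8a carries fluorine is therefore both the enolate donor for C3 and the activator for displacement at C8a. C8a is para only to the weakly donating C6 aryloxy oxygen and meta to the C5 and C7 oxygens, and O1 is benzylic at C2, so it can arrive as the aldehyde oxygen.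
- Forward order: ring A unit → diaryl ether → bromine placeholder at the future C4a → chalcone → flavone rings (apigenin half) → acetyl → enol silane → ring C in one aldol/fluoride-displacement annulation → debenzylation.
- Stereochemistry: C2 (S) is set in the aldol event by a chiral ammonium cation paired with the enolate. Ring closure breaks no bond at C2 and no base is used afterwards. The 6-O (not 8-O) linkage follows from fluorine standing para to the aryloxy group.

Key step: step 11

Assumption: step 11 is written for whichever of the two pseudoenantiomeric cinchona-derived cations leaves the Si face of aldehyde 15 open.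

**Route**

Step 1
Reactants: 1 2,6-dibromo-4-fluorophenol
Product: 2 1,3-dibromo-5-fluoro-2-(methoxymethoxy)benzene
Conditions: MOMCl, K2CO3, acetone, 0 °C to rt
Reagents that add atoms: chloromethyl methyl ether COCCl
Why: Williamson-type O-alkylation of the acidic dibromophenol masks the central oxygen as a base-stable methoxymethyl acetal for the copper step.

Step 2
Reactants: 2 1,3-dibromo-5-fluoro-2-(methoxymethoxy)benzene
Product: 3 1,3-bis(benzyloxy)-5-fluoro-2-(methoxymethoxy)benzene
Conditions: BnOH, CuI (10 mol %), 3,4,7,8-tetramethyl-1,10-phenanthroline (20 mol %), Cs2CO3, toluene, 110 °C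
Reagents that add atoms: benzyl alcohol OCc1ccccc1
Why: Ullmann-type copper-catalysed C–O coupling of both aryl bromides with the primary alcohol, in which the unactivated fluoride and the acetal are not touched.

Step 3
Reactants: 3 1,3-bis(benzyloxy)-5-fluoro-2-(methoxymethoxy)benzene
Product: 4 2,6-bis(benzyloxy)-4-fluorophenol
Conditions: 3 M HCl (cat.), MeOH–THF, 50 °C
Reagents that add atoms: none
Why: Acid-catalysed acetal exchange with methanol frees the phenol, while benzyl ethers are stable to dilute acid.

Step 4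
Reactants: 4 2,6-bis(benzyloxy)-4-fluorophenol; 5 4-fluorobenzaldehyde
Product: 6 4-[2,6-bis(benzyloxy)-4-fluorophenoxy]benzaldehyde
Conditions: K2CO3, DMF, N2, 110 °C
Reagents that add atoms: none
Why: Nucleophilic aromatic substitution (SNAr) in which only the fluoride of 5 is activated (para formyl) and the fluoride on the electron-rich ring of 4 is not, so the hindered phenoxide is arylated at oxygen alone.

Step 5
Reactants: 6 4-[2,6-bis(benzyloxy)-4-fluorophenoxy]benzaldehyde
Product: 7 4-[2,6-bis(benzyloxy)-3-bromo-4-fluorophenoxy]benzaldehyde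
Conditions: NBS (1.05 equiv), MeCN, 0 °C to rt, dark
Reagents that add atoms: N-bromosuccinimide O=C1CCC(=O)N1Br
Why: Electrophilic aromatic bromination at one of the two equivalent free positions of the trioxygenated ring (ortho and para to benzyloxy groups), which gives a single monobromide and leaves the formyl-deactivated ring alone.

Step 6
Reactants: 8 2',4',6'-trihydroxyacetophenone
Product: 9 1-[2,4-bis(benzyloxy)-6-hydroxyphenyl]ethan-1-one
Conditions: BnBr (2.1 equiv), K2CO3, DMF, rt
Reagents that add atoms: benzyl bromide BrCc1ccccc1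
Why: Williamson ether synthesis in which the hydroxyl that is hydrogen-bonded to the acetyl carbonyl is the least nucleophilic and stays free.

Step 7
Reactants: 7 4-[2,6-bis(benzyloxy)-3-bromo-4-fluorophenoxy]benzaldehyde; 9 1-[2,4-bis(benzyloxy)-6-hydroxyphenyl]ethan-1-one
Product: 10 E-configured 2'-hydroxychalcone
Conditions: KOH (aq. 50 %), EtOH–THF, rt
Reagents that add atoms: none
Why: Claisen–Schmidt condensation in which 9 is the only enolisable partner and 7 the only aldehyde, which should give the E-chalcone (any flavanone formed by ring closure is carried on, since step 8 oxidises both).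

Step 8
Reactants: 10 E-configured 2'-hydroxychalcone
Product: 11 5,7-bis(benzyloxy)-2-{4-[2,6-bis(benzyloxy)-3-bromo-4-fluorophenoxy]phenyl}-4H-chromen-4-one
Conditions: I2 (10 mol %), DMSO, 130 °C
Reagents that add atoms: none
Why: Iodine-catalysed oxidative cyclisation of a 2'-hydroxychalcone (oxa-Michael addition, α-iodination, elimination, with DMSO as terminal oxidant) gives the flavone, and the aryl bromide and fluoride are inert.

Step 9
Reactants: 11 5,7-bis(benzyloxy)-2-{4-[2,6-bis(benzyloxy)-3-bromo-4-fluorophenoxy]phenyl}-4H-chromen-4-one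
Product: 13 1-(2,4-bis(benzyloxy)-3-{4-[5,7-bis(benzyloxy)-4-oxo-4H-chromen-2-yl]phenoxy}-6-fluorophenyl)ethan-1-one, via ethoxyvinyl arene 12 (not isolated)
Conditions: tributyl(1-ethoxyvinyl)stannane, Pd(PPh3)4 (5 mol %), toluene, 105 °C; then 1 M HCl, THF, rt
Reagents that add atoms: tributyl(1-ethoxyvinyl)stannane CCCC[Sn](CCCC)(CCCC)C(=C)OCC; water O
Why: Stille coupling with an acetyl anion equivalent followed by enol ether hydrolysis places the acetyl group on the carbon between benzyloxy and fluorine, and doing so only now avoids any crossed condensation with the aldehyde used in steps 4 to 7.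

Step 10
Reactants: 13 1-(2,4-bis(benzyloxy)-3-{4-[5,7-bis(benzyloxy)-4-oxo-4H-chromen-2-yl]phenoxy}-6-fluorophenyl)ethan-1-one
Product: 14 trimethylsilyl enol ether of 13
Conditions: LiN(SiMe3)2, Me3SiCl (in situ quench), THF, −78 °C; non-aqueous work-up
Reagents that add atoms: chlorotrimethylsilane C[Si](C)(C)Cl
Why: Kinetic deprotonation of the only acidic C–H (the acetyl methyl) with in situ silyl trapping gives the silyl enol ether, the flavone having no enolisable hydrogen.

Step 11
Reactants: 14 trimethylsilyl enol ether of 13; 15 4-(benzyloxy)benzaldehyde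
Product: 17 (2S)-5,7-bis(benzyloxy)-2-[4-(benzyloxy)phenyl]-6-{4-[5,7-bis(benzyloxy)-4-oxo-4H-chromen-2-yl]phenoxy}-2,3-dihydro-4H-chromen-4-one, via silyl aldol ether 16 (not isolated)
Conditions: N-(9-anthracenylmethyl)-O-benzylcinchoninium or -cinchonidinium hydrogen difluoride (5 mol % of the salt that gives (2S)-17), 15 (1.3 equiv), toluene–CH2Cl2, −78 °C, then −20 °C; pH 7 buffer
Reagents that add atoms: none
Why: Proposed new method: fluoride of the ammonium salt removes the silyl group of 14 and the resulting enolate, held in a contact ion pair with the chiral cation, adds through C3 to the carbonyl carbon of 15 (C2–C3 bond) and is turned over at −78 °C by silyl transfer from 14 to give 16; on warming, the catalytic amount of ammonium alkoxide attacks C8a of ring A (O1–C8a bond) and expels fluoride, which desilylates the next molecule of 16, so that the leaving group of the second bond formation is the Lewis base of the first and only Me3SiF is lost. The closest known reaction types are the Mukaiyama aldol addition of silyl enol ethers to aromatic aldehydes under cinchona-derived ammonium fluoride or bifluoride catalysis, the leaving-group-rebound Michael addition–lactonisation catalysed by chiral ammonium phenoxides, and the alkoxide–fluoroarene closure of the pyran ring in flavan-3-ol synthesis. Ring C closes by addition–elimination at the aromatic carbon C8a (an oxa-Michael-type 6-endo attack on the C8a=C4a–C4=O system followed by loss of fluoride) with the alkoxide oxygen as nucleophile and no bond to C2 broken. The stereocentre C2 is fixed in the aldol addition by the chiral cation, whose anthracenylmethyl and benzyl groups are expected to leave the Si face of the aldehyde open, and it is carried unchanged into the flavanone. The step needs site selectivity for closure at C8a and not at C5, secured because only C8a carries fluorine while the benzyloxy group at C5 is no leaving group, which also fixes the 6-O linkage; it needs chemoselectivity over the flavone, secured by the absence of any Lewis acid that could turn the flavone carbonyl into a pyrylium electrophile; and it needs ring closure to outrun retro-aldol cleavage and β-elimination, which the ortho carbonyl activation, the intramolecularity and the low stationary concentration of alkoxide favour.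

Step 12
Reactants: 17 (2S)-5,7-bis(benzyloxy)-2-[4-(benzyloxy)phenyl]-6-{4-[5,7-bis(benzyloxy)-4-oxo-4H-chromen-2-yl]phenoxy}-2,3-dihydro-4H-chromen-4-one
Product: 18 CNP0206535.1
Conditions: H2 (1 atm), Pd/C (10 wt % Pd), THF–MeOH, rt
Reagents that add atoms: none
Why: Catalytic hydrogenolysis of the five benzyl ethers under neutral conditions, which should not touch the base-labile C2 stereocentre.

**Compound list**

1 | 2,6-dibromo-4-fluorophenol | Oc1c(Br)cc(F)cc1Br | starting material
2 | 1,3-dibromo-5-fluoro-2-(methoxymethoxy)benzene | COCOc1c(Br)cc(F)cc1Br | intermediate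
3 | 1,3-bis(benzyloxy)-5-fluoro-2-(methoxymethoxy)benzene | COCOc1c(OCc2ccccc2)cc(F)cc1OCc1ccccc1 | intermediate
4 | 2,6-bis(benzyloxy)-4-fluorophenol | Oc1c(OCc2ccccc2)cc(F)cc1OCc1ccccc1 | intermediate
5 | 4-fluorobenzaldehyde | O=Cc1ccc(F)cc1 | starting material
6 | 4-[2,6-bis(benzyloxy)-4-fluorophenoxy]benzaldehyde | O=Cc1ccc(Oc2c(OCc3ccccc3)cc(F)cc2OCc2ccccc2)cc1 | intermediate
7 | 4-[2,6-bis(benzyloxy)-3-bromo-4-fluorophenoxy]benzaldehyde | O=Cc1ccc(Oc2c(OCc3ccccc3)cc(F)c(Br)c2OCc2ccccc2)cc1 | intermediate
8 | 1-(2,4,6-trihydroxyphenyl)ethan-1-one (2',4',6'-trihydroxyacetophenone) | CC(=O)c1c(O)cc(O)cc1O | starting material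
9 | 1-[2,4-bis(benzyloxy)-6-hydroxyphenyl]ethan-1-one | CC(=O)c1c(O)cc(OCc2ccccc2)cc1OCc1ccccc1 | intermediate
10 | (2E)-1-[2,4-bis(benzyloxy)-6-hydroxyphenyl]-3-{4-[2,6-bis(benzyloxy)-3-bromo-4-fluorophenoxy]phenyl}prop-2-en-1-one | O=C(/C=C/c1ccc(Oc2c(OCc3ccccc3)cc(F)c(Br)c2OCc2ccccc2)cc1)c1c(O)cc(OCc2ccccc2)cc1OCc1ccccc1 | intermediate
11 | 5,7-bis(benzyloxy)-2-{4-[2,6-bis(benzyloxy)-3-bromo-4-fluorophenoxy]phenyl}-4H-chromen-4-one | O=c1cc(-c2ccc(Oc3c(OCc4ccccc4)cc(F)c(Br)c3OCc3ccccc3)cc2)oc2cc(OCc3ccccc3)cc(OCc3ccccc3)c12 | intermediate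
12 | 5,7-bis(benzyloxy)-2-{4-[2,6-bis(benzyloxy)-3-(1-ethoxyethenyl)-4-fluorophenoxy]phenyl}-4H-chromen-4-one | CCOC(=C)c1c(F)cc(OCc2ccccc2)c(Oc2ccc(-c3cc(=O)c4c(OCc5ccccc5)cc(OCc5ccccc5)cc4o3)cc2)c1OCc1ccccc1 | intermediate
13 | 1-(2,4-bis(benzyloxy)-3-{4-[5,7-bis(benzyloxy)-4-oxo-4H-chromen-2-yl]phenoxy}-6-fluorophenyl)ethan-1-one | CC(=O)c1c(F)cc(OCc2ccccc2)c(Oc2ccc(-c3cc(=O)c4c(OCc5ccccc5)cc(OCc5ccccc5)cc4o3)cc2)c1OCc1ccccc1 | intermediate
14 | 5,7-bis(benzyloxy)-2-[4-(2,6-bis(benzyloxy)-4-fluoro-3-{1-[(trimethylsilyl)oxy]ethenyl}phenoxy)phenyl]-4H-chromen-4-one | C=C(O[Si](C)(C)C)c1c(F)cc(OCc2ccccc2)c(Oc2ccc(-c3cc(=O)c4c(OCc5ccccc5)cc(OCc5ccccc5)cc4o3)cc2)c1OCc1ccccc1 | intermediate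
15 | 4-(benzyloxy)benzaldehyde | O=Cc1ccc(OCc2ccccc2)cc1 | starting material
16 | (3S)-3-[4-(benzyloxy)phenyl]-1-(2,4-bis(benzyloxy)-3-{4-[5,7-bis(benzyloxy)-4-oxo-4H-chromen-2-yl]phenoxy}-6-fluorophenyl)-3-[(trimethylsilyl)oxy]propan-1-one | O=C(C[C@H](O[Si](C)(C)C)c1ccc(OCc2ccccc2)cc1)c1c(F)cc(OCc2ccccc2)c(Oc2ccc(-c3cc(=O)c4c(OCc5ccccc5)cc(OCc5ccccc5)cc4o3)cc2)c1OCc1ccccc1 | intermediate
17 | (2S)-5,7-bis(benzyloxy)-2-[4-(benzyloxy)phenyl]-6-{4-[5,7-bis(benzyloxy)-4-oxo-4H-chromen-2-yl]phenoxy}-2,3-dihydro-4H-chromen-4-one | O=C1C[C@@H](c2ccc(OCc3ccccc3)cc2)Oc2cc(OCc3ccccc3)c(Oc3ccc(-c4cc(=O)c5c(OCc6ccccc6)cc(OCc6ccccc6)cc5o4)cc3)c(OCc3ccccc3)c21 | intermediate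
18 | (2S)-6-[4-(5,7-dihydroxy-4-oxo-4H-chromen-2-yl)phenoxy]-5,7-dihydroxy-2-(4-hydroxyphenyl)-2,3-dihydro-4H-chromen-4-one (CNP0206535.1) | O=C1C[C@@H](c2ccc(O)cc2)Oc2cc(O)c(Oc3ccc(-c4cc(=O)c5c(O)cc(O)cc5o4)cc3)c(O)c21 | target

**Step count and risks**

Total step count: 12. Longest linear sequence: 11 steps (steps 1 to 5 and 7 to 12, from 2,6-dibromo-4-fluorophenol); step 6 is a one-step side branch.

Steps most likely to fail:

1. Step 11 (Proposed new method). Facial selectivity of the ion-paired aldol addition may be poor. Retro-aldol cleavage or β-elimination of the alkoxide may outrun fluoride displacement. The product may racemise by base-induced ring opening if the mixture is warmed too far. The fallback uses known chemistry and forms the C2–aryl bond instead. It sets out from 13: Claisen formylation (HCO2Et, NaH, THF) should give the hydroxymethylene ketone (2Z)-1-(2,4-bis(benzyloxy)-3-{4-[5,7-bis(benzyloxy)-4-oxo-4H-chromen-2-yl]phenoxy}-6-fluorophenyl)-3-hydroxyprop-2-en-1-one F1. Warming with K2CO3 in DMF should close it by enolate-oxygen displacement of fluoride (the known cyclisation of 1-(2-fluorophenyl)-1,3-dicarbonyl compounds) to the chromone 5,7-bis(benzyloxy)-6-{4-[5,7-bis(benzyloxy)-4-oxo-4H-chromen-2-yl]phenoxy}-4H-chromen-4-one F2. Asymmetric conjugate addition of 4-(benzyloxy)phenylboronic acid then comes back to the route at 17. Its conditions are Pd(OCOCF3)2, 4-tert-butyl-2-(pyridin-2-yl)-4,5-dihydro-1,3-oxazole in the antipode that gives the 2S product, NH4PF6, H2O, ClCH2CH2Cl, 60 °C. The 2-aryl-substituted flavone is too hindered to compete.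

2. Step 2. The double coupling may stall after one C–O bond, or the alkoxide may reduce a C–Br bond (hydrodebromination). The fallback replaces C–O coupling by C–B formation and oxidation. It sets out from 2: double Miyaura borylation (B2pin2, PdCl2(dppf), KOAc, dioxane, 90 °C) should give 2,2'-[5-fluoro-2-(methoxymethoxy)-1,3-phenylene]bis(4,4,5,5-tetramethyl-1,3,2-dioxaborolane) F3. Oxidation (H2O2, NaOH, THF, 0 °C) should give 5-fluoro-2-(methoxymethoxy)benzene-1,3-diol F4. Williamson benzylation (BnBr, K2CO3, DMF) comes back to the route at 3.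

3. Step 12. Over-reduction may occur (saturation of the flavone C2=C3 bond or hydrogenolysis of the benzylic C2–O1 bond of the flavanone), or the reaction may stall when partly debenzylated material precipitates. The fallback replaces hydrogenolysis by Lewis-acid debenzylation. It sets out from 17 (BCl3, pentamethylbenzene as benzyl cation scavenger, CH2Cl2, −78 °C) and comes back at 18. No new compound is made (F0).

Further compounds
F1 | step 11 | (2Z)-1-(2,4-bis(benzyloxy)-3-{4-[5,7-bis(benzyloxy)-4-oxo-4H-chromen-2-yl]phenoxy}-6-fluorophenyl)-3-hydroxyprop-2-en-1-one | O/C=C\C(=O)c1c(F)cc(OCc2ccccc2)c(Oc2ccc(-c3cc(=O)c4c(OCc5ccccc5)cc(OCc5ccccc5)cc4o3)cc2)c1OCc1ccccc1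
F2 | step 11 | 5,7-bis(benzyloxy)-6-{4-[5,7-bis(benzyloxy)-4-oxo-4H-chromen-2-yl]phenoxy}-4H-chromen-4-one | O=c1ccoc2cc(OCc3ccccc3)c(Oc3ccc(-c4cc(=O)c5c(OCc6ccccc6)cc(OCc6ccccc6)cc5o4)cc3)c(OCc3ccccc3)c12
F3 | step 2 | 2,2'-[5-fluoro-2-(methoxymethoxy)-1,3-phenylene]bis(4,4,5,5-tetramethyl-1,3,2-dioxaborolane) | COCOc1c(B2OC(C)(C)C(C)(C)O2)cc(F)cc1B1OC(C)(C)C(C)(C)O1
F4 | step 2 | 5-fluoro-2-(methoxymethoxy)benzene-1,3-diol | COCOc1c(O)cc(F)cc1O
F0 | step 12 | none | none
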